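- Solid monomer outnumbers initiator 833 to one in the flask, so write the balance of initiator first: what ends up in chains, set against the initiator charged.

common to all: solid monomer 0.050 M
- beta: initiator 60 µM; the very flask that is asked about, followed so far
- gamma: initiator 40 µM; run made earlier
- flask: initiator 60 µM; time 2.5 h

| run | time / min | monomer in chains / % | free monomer / % |
|---|---|---|---|
| beta | 6.00 | 1.2 | 1.8 |
| beta | 10.0 | 0.3 | 2.7 |
| beta | 15.0 | 0.5 | 7.1 |
| beta | 25.0 | 1.3 | 7.8 |
| beta | 50.0 | 0.5 | 16.3 |
| beta | 80.0 | 0 | 20.8 |
| gamma | 8.00 | 0 | 0.9 |
| gamma | 20.0 | 0.4 | 8.4 |
| gamma | 40.0 | 0.3 | 12.4 |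
| gamma | 60.0 | 0 | 17.3 |
| gamma | 80.0 | 3.4 | 20.1 |
| gamma | 120 | 3.2 | 26.9 |

(readings scatter by 1 percentage point)

- given per volume of solution although it is solid: solid monomer
- at the start none of the solid monomer is in solution
- free monomer is what solid monomer becomes in solution

- north: doubling the solubility of the solid monomer, all else as stated
- south-west: doubling the dissolution coefficient of the solid monomer, all else as stated

- how much monomer in chains there is at 2.5 h, in percent of the solid monomer charged
- concentration of free monomer in solution at 15 min, in percent of saturation
- the change that raises the amount of monomer in chains at 2.5 h, in percent of the solid monomer charged most ("none" if none brings more than 2 percentage points) (north / south-west / none)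
- amount of monomer in chains at 2.5 h, in percent of the solid monomer charged, after north

- The gamma run reads 3.2% in chains at 120 min, with a scatter of 1 percentage point, from 40 µM of initiator and 0.050 M of solid monomer. That gives 40.0: this is the chain load, monomer in chains per initiator charged, a rough kind of kinetic chain length.
- My own reckoning holds that load for the flask, which runs longer, to 2.5 h, and carries more initiator, 60 µM. Multiplying the load by [initiator] and dividing by [solid monomer] gives 4.80% in chains.
- For the next run, leave both charges as they are and try to raise [free monomer]. At 80.0 min the beta run reads 20.8% and the gamma run 20.1% of free monomer, so changing initiator from 40 µM to 60 µM shows no effect on it beyond the scatter. Of the two changes, I would run north, which raises the ceiling of [free monomer].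
- The forecast gives 5% (2.5% to 9%) for the flask, 15% of saturation at 15 min, north as the best change, and 10.5% after it. Its ground for that choice is: “Doubling solubility doubles the driving force”. Its 5% comes from its own fit, not from my load.

    solid monomer ⇌ free monomer, rate k1*(cs1 - [free monomer]) while solid is left; crystals form when [free monomer] > cs1 (solubility = 21.0 mM, k = 0.580 h⁻¹)
    2 growing radical → dead chain (k = 5.20 × 10⁶ M⁻¹ s⁻¹)
    initiator → 2 initiating radical (k = 0.470 h⁻¹)
    free monomer + initiating radical → growing radical + monomer in chains (k = 27000 M⁻¹ s⁻¹)
    free monomer + growing radical → monomer in chains + growing radical, rate k5*[growing radical]*[free monomer] (k = 4.60 × 10⁶ M⁻¹ h⁻¹)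

- The flask holds 5.84% in chains at 2.5 h and stands at 13.2% of saturation at 0.250 h. North gains 5.7 points against 2.7 points for south-west, reaching 11.5%. The chain load read from the gamma run was 40.0, with the scatter of that reading; the chain load of the flask comes to 48.7. A neighbour charged with 0.020 M of solid monomer and the same initiator reaches 14.6%, a load of 48.6, with [free monomer] at 14.4 mM at 2.50 h against 14.4 mM in the flask.

(All runs are calculated for an exercise, noise included.)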